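The route rests on cutting the C4–C4a bond between the ketone carbon of ring C and ring A. The key step exploits that C4a lies between two oxygenated carbons of ring A (C8a–O1 and C5–O): a bromine placed there undergoes bromine–lithium exchange, and the chelated aryllithium acylates a tethered Weinreb amide (Parham cyclisation), closing the pyranone ring under conditions that spare the prenyl group, the benzofuran and the acid-labile benzylic C2–O1 ether. The precursor is an (S)-3-aryl-3-(2-bromoaryloxy) Weinreb propanamide with all phenols as MOM ethers, assembled by Mitsunobu inversion of an (R)-benzylic alcohol from Noyori transfer hydrogenation.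

Key step: step 12

Remark: flavanone numbering is used throughout (O1, C2, C3, C4, C4a, C5–C8, C8a; ring A = phloroglucinol ring, ring C = pyranone, ring B = benzofuran), and tert-butyl (2-methylbut-3-en-2-yl) carbonate is assumed to be a catalogue reagent.

**Step 1**
Reactants: 1 5-iodovanillin (4-hydroxy-3-iodo-5-methoxybenzaldehyde), 2 ethynyltrimethylsilane
Product: 5 7-methoxy-1-benzofuran-5-carbaldehyde, via alkynylphenol 3 (not isolated), via 2-silylbenzofuran 4 (not isolated)
Conditions: Pd(PPh3)2Cl2 (cat.), CuI (cat.), Et3N, DMF, rt → 60 °C; then Bu4NF, THF, 60 °C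
Reagents that add atoms: none
Why: Sonogashira coupling at the C–I bond next to the free phenol, 5-endo-dig closure of the resulting o-alkynylphenol under the copper/amine conditions and fluoride protodesilylation of C2 should deliver the 2,3-unsubstituted benzofuran in one flask, a standard o-iodophenol heteroannulation.

**Step 2**
Reactants: 5 7-methoxy-1-benzofuran-5-carbaldehyde
Product: 6 7-hydroxy-1-benzofuran-5-carbaldehyde
Conditions: BBr3, CH2Cl2, −78 → 0 °C; then H2O
Reagents that add atoms: none
Why: Lewis-acid ether cleavage with BBr3 (O-demethylation) should free the C7 phenol at low temperature, conditions under which aryl aldehydes and the furan ring are known to survive.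

**Step 3**
Reactants: 6 7-hydroxy-1-benzofuran-5-carbaldehyde, 7 tert-butyl (2-methylbut-3-en-2-yl) carbonate
Product: 8 7-[(2-methylbut-3-en-2-yl)oxy]-1-benzofuran-5-carbaldehyde
Conditions: Pd(PPh3)4 (cat.), THF, 0 °C → rt
Reagents that add atoms: none
Why: Tsuji–Trost O-allylation: ionisation of the tertiary carbonate by zerovalent palladium and kinetic attack of the phenoxide at the more substituted allyl terminus should give the tertiary 1,1-dimethylallyl ether, and the low temperature prevents its equilibration to the linear prenyl ether.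

**Step 4**
Reactants: 8 7-[(2-methylbut-3-en-2-yl)oxy]-1-benzofuran-5-carbaldehyde
Product: 10 7-hydroxy-6-(3-methylbut-2-en-1-yl)-1-benzofuran-5-carbaldehyde, via dienone 9 (not isolated)
Conditions: N,N-diethylaniline, 130 °C
Reagents that add atoms: none
Why: Aromatic Claisen rearrangement: the [3,3] shift can only end productively at C6 because the other ortho position C7a is the ring-fusion carbon, so the chair transition state transposes the 1,1-dimethylallyl group into a C6 3-methylbut-2-enyl group and dienone 9 tautomerises to the phenol.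

**Step 5**
Reactants: 10 7-hydroxy-6-(3-methylbut-2-en-1-yl)-1-benzofuran-5-carbaldehyde
Product: 11 7-(methoxymethoxy)-6-(3-methylbut-2-en-1-yl)-1-benzofuran-5-carbaldehyde
Conditions: MOMCl, i-Pr2NEt, CH2Cl2, 0 °C → rt
Reagents that add atoms: chloromethyl methyl ether (MOMCl), COCCl
Why: Base-mediated O-alkylation with MOMCl (acetal protection) masks the C7 phenol in a form stable to the enolate, hydride, Mitsunobu and organolithium steps ahead.

**Step 6**
Reactants: 11 7-(methoxymethoxy)-6-(3-methylbut-2-en-1-yl)-1-benzofuran-5-carbaldehyde, 12 N-methoxy-N-methylacetamide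
Product: 14 rac-3-hydroxy-N-methoxy-3-[7-(methoxymethoxy)-6-(3-methylbut-2-en-1-yl)-1-benzofuran-5-yl]-N-methylpropanamide, via lithium enolate 13 (not isolated)
Conditions: 12, LiN(i-Pr)2 (LDA), THF, −78 °C; then 11, −78 °C; AcOH quench
Reagents that add atoms: none
Why: Aldol addition of the preformed lithium enolate of the Weinreb acetamide to the aldehyde at −78 °C installs C3 and C4 of the later ring C, and the configuration of the carbinol is irrelevant because it is oxidised in the next step.

**Step 7**
Reactants: 14 rac-3-hydroxy-N-methoxy-3-[7-(methoxymethoxy)-6-(3-methylbut-2-en-1-yl)-1-benzofuran-5-yl]-N-methylpropanamide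
Product: 15 N-methoxy-3-[7-(methoxymethoxy)-6-(3-methylbut-2-en-1-yl)-1-benzofuran-5-yl]-N-methyl-3-oxopropanamide
Conditions: Dess–Martin periodinane, CH2Cl2, 0 °C → rt
Reagents that add atoms: none
Why: Dess–Martin oxidation converts the benzylic secondary alcohol into the aryl ketone under neutral conditions that leave the prenyl alkene, the furan and the MOM ether alone.

**Step 8**
Reactants: 15 N-methoxy-3-[7-(methoxymethoxy)-6-(3-methylbut-2-en-1-yl)-1-benzofuran-5-yl]-N-methyl-3-oxopropanamide
Product: 16 (3R)-3-hydroxy-N-methoxy-3-[7-(methoxymethoxy)-6-(3-methylbut-2-en-1-yl)-1-benzofuran-5-yl]-N-methylpropanamide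
Conditions: RuCl[(R,R)-TsDPEN](p-cymene) (cat.), HCO2H–Et3N (5:2 azeotrope), EtOAc, rt
Reagents that add atoms: none
Why: Noyori asymmetric transfer hydrogenation: the ruthenium hydride bearing (R,R)-TsDPEN reduces the aryl ketone through the outer-sphere six-membered transition state in which the aryl ring contacts the p-cymene ligand, which should set the (R) carbinol (the mirror image of the (S,S)-catalyst/(S)-1-arylethanol pairing) without reducing the alkenes.

**Step 9**
Reactants: 17 phloroglucinol (benzene-1,3,5-triol)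
Product: 18 3,5-bis(methoxymethoxy)phenol
Conditions: MOMCl (2 equiv), i-Pr2NEt, DMF, 0 °C → rt
Reagents that add atoms: chloromethyl methyl ether (MOMCl), COCCl
Why: Stoichiometry-controlled O-alkylation caps two of the three equivalent hydroxyls as MOM ethers, and the bis-ether is separated from mono- and tris-ether by chromatography.

**Step 10**
Reactants: 18 3,5-bis(methoxymethoxy)phenol
Product: 19 2-bromo-3,5-bis(methoxymethoxy)phenol
Conditions: NBS (1 equiv), i-Pr2NH (cat.), CH2Cl2, −78 → 0 °C
Reagents that add atoms: N-bromosuccinimide (NBS), O=C1CCC(=O)N1Br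
Why: Amine-mediated ortho-bromination of a phenol (electrophilic aromatic substitution in which the N-bromoamine is delivered through a hydrogen bond to the OH) should place the bromine at C2 between the hydroxyl and a MOM ether, not at C4 between the two MOM ethers.

**Step 11**
Reactants: 16 (3R)-3-hydroxy-N-methoxy-3-[7-(methoxymethoxy)-6-(3-methylbut-2-en-1-yl)-1-benzofuran-5-yl]-N-methylpropanamide, 19 2-bromo-3,5-bis(methoxymethoxy)phenol
Product: 20 (3S)-3-[2-bromo-3,5-bis(methoxymethoxy)phenoxy]-N-methoxy-3-[7-(methoxymethoxy)-6-(3-methylbut-2-en-1-yl)-1-benzofuran-5-yl]-N-methylpropanamide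
Conditions: PPh3, DIAD, toluene, 0 °C → rt
Reagents that add atoms: none
Why: Mitsunobu etherification: the acidic o-bromophenol protonates the betaine and its phenoxide displaces the alkoxyphosphonium by SN2 with inversion, converting the (R) alcohol into the (S) benzylic aryl ether that becomes C2–O1.

**Step 12**
Reactants: 20 (3S)-3-[2-bromo-3,5-bis(methoxymethoxy)phenoxy]-N-methoxy-3-[7-(methoxymethoxy)-6-(3-methylbut-2-en-1-yl)-1-benzofuran-5-yl]-N-methylpropanamide
Product: 23 (2S)-5,7-bis(methoxymethoxy)-2-[7-(methoxymethoxy)-6-(3-methylbut-2-en-1-yl)-1-benzofuran-5-yl]-2,3-dihydro-4H-chromen-4-one, via aryllithium 21 (not isolated), via lithium hemiaminal 22 (not isolated)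
Conditions: t-BuLi (2.1 equiv), THF, −78 °C; then AcOH, −78 °C → rt
Reagents that add atoms: none
Why: Bromine–lithium exchange at C4a (the second equivalent of t-BuLi destroys the t-BuBr formed) gives aryllithium 21, held between the C5 MOM ether and the O1 ether oxygen, which adds to the Weinreb amide carbonyl C4 to give the lithium-chelated N-methoxy hemiaminal 22, and this collapses to the C4 ketone only on the acidic quench. This is a Parham cyclisation (cycloacylation), the established anionic route from o-bromoaryl ethers with a tethered Weinreb amide to chroman-4-ones. Ring C (O1, C2, C3, C4, C4a, C8a) closes by a 6-exo-trig addition to the amide C=O. No stereocentre is created in the product, and the (S) centre at C2 set in step 11 is preserved because hemiaminal 22 cannot enolise at C3 and so cannot open by retro-oxa-Michael reaction before the cold acetic acid quench. The step needs the exchange to outrun deprotonation at C3 (which would expel the phenoxide by E1cB), lithiation of furan C2 and attack of t-BuLi on the amide; the very fast exchange of an aryl bromide flanked by two oxygens at −78 °C and the intramolecular six-membered delivery should secure this, and the site of C–C bond formation is fixed by the bromine.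

**Step 13**
Reactants: 23 (2S)-5,7-bis(methoxymethoxy)-2-[7-(methoxymethoxy)-6-(3-methylbut-2-en-1-yl)-1-benzofuran-5-yl]-2,3-dihydro-4H-chromen-4-one
Product: 24 (2S)-5,7-dihydroxy-2-[7-hydroxy-6-(3-methylbut-2-en-1-yl)-1-benzofuran-5-yl]-2,3-dihydro-4H-chromen-4-one
Conditions: HCl (3 M aq.), MeOH, 45 °C
Reagents that add atoms: none
Why: Acid-catalysed acetal exchange with methanol removes the three MOM ethers (the hydrogen-bonded C5 one fastest) under conditions mild enough that the prenyl group should not cyclise onto the neighbouring phenol and the C2 centre, which epimerises only through base-induced ring opening, is retained.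

**Compound list**
1 | 5-iodovanillin (4-hydroxy-3-iodo-5-methoxybenzaldehyde) | COc1cc(C=O)cc(I)c1O | starting material
2 | ethynyltrimethylsilane | C#C[Si](C)(C)C | starting material
3 | 4-hydroxy-3-methoxy-5-[(trimethylsilyl)ethynyl]benzaldehyde (formed in the flask) | COc1cc(C=O)cc(C#C[Si](C)(C)C)c1O | intermediate
4 | 7-methoxy-2-(trimethylsilyl)-1-benzofuran-5-carbaldehyde (formed in the flask) | COc1cc(C=O)cc2cc([Si](C)(C)C)oc12 | intermediate
5 | 7-methoxy-1-benzofuran-5-carbaldehyde | COc1cc(C=O)cc2ccoc12 | intermediate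
6 | 7-hydroxy-1-benzofuran-5-carbaldehyde | Oc1cc(C=O)cc2ccoc12 | intermediate
7 | tert-butyl (2-methylbut-3-en-2-yl) carbonate | CC(C)(C)OC(=O)OC(C)(C)C=C | starting material
8 | 7-[(2-methylbut-3-en-2-yl)oxy]-1-benzofuran-5-carbaldehyde | C=CC(C)(C)Oc1cc(C=O)cc2ccoc12 | intermediate
9 | 6-(3-methylbut-2-en-1-yl)-7-oxo-6,7-dihydro-1-benzofuran-5-carbaldehyde (formed in the flask) | O=CC1=CC2=C(OC=C2)C(=O)C1CC=C(C)C | intermediate
10 | 7-hydroxy-6-(3-methylbut-2-en-1-yl)-1-benzofuran-5-carbaldehyde | CC(C)=CCc1c(C=O)cc2ccoc2c1O | intermediate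
11 | 7-(methoxymethoxy)-6-(3-methylbut-2-en-1-yl)-1-benzofuran-5-carbaldehyde | CC(C)=CCc1c(C=O)cc2ccoc2c1OCOC | intermediate
12 | N-methoxy-N-methylacetamide | CC(=O)N(C)OC | starting material
13 | lithium 1-[methoxy(methyl)amino]ethenolate, the enolate of 12 (formed in the flask) | [Li]OC(=C)N(C)OC | intermediate
14 | rac-3-hydroxy-N-methoxy-3-[7-(methoxymethoxy)-6-(3-methylbut-2-en-1-yl)-1-benzofuran-5-yl]-N-methylpropanamide | CC(C)=CCc1c(C(O)CC(=O)N(C)OC)cc2ccoc2c1OCOC | intermediate
15 | N-methoxy-3-[7-(methoxymethoxy)-6-(3-methylbut-2-en-1-yl)-1-benzofuran-5-yl]-N-methyl-3-oxopropanamide | CC(C)=CCc1c(C(=O)CC(=O)N(C)OC)cc2ccoc2c1OCOC | intermediate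
16 | (3R)-3-hydroxy-N-methoxy-3-[7-(methoxymethoxy)-6-(3-methylbut-2-en-1-yl)-1-benzofuran-5-yl]-N-methylpropanamide | CC(C)=CCc1c([C@@H](CC(=O)N(C)OC)O)cc2ccoc2c1OCOC | intermediate
17 | phloroglucinol (benzene-1,3,5-triol) | Oc1cc(O)cc(O)c1 | starting material
18 | 3,5-bis(methoxymethoxy)phenol | COCOc1cc(O)cc(OCOC)c1 | intermediate
19 | 2-bromo-3,5-bis(methoxymethoxy)phenol | COCOc1cc(O)c(Br)c(OCOC)c1 | intermediate
20 | (3S)-3-[2-bromo-3,5-bis(methoxymethoxy)phenoxy]-N-methoxy-3-[7-(methoxymethoxy)-6-(3-methylbut-2-en-1-yl)-1-benzofuran-5-yl]-N-methylpropanamide | CC(C)=CCc1c([C@H](CC(=O)N(C)OC)Oc2cc(OCOC)cc(OCOC)c2Br)cc2ccoc2c1OCOC | intermediate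
21 | aryllithium of 20, lithium in place of bromine at C4a (formed in the flask) | CC(C)=CCc1c([C@H](CC(=O)N(C)OC)Oc2cc(OCOC)cc(OCOC)c2[Li])cc2ccoc2c1OCOC | intermediate
22 | lithium (2S)-4-[methoxy(methyl)amino]-5,7-bis(methoxymethoxy)-2-[7-(methoxymethoxy)-6-(3-methylbut-2-en-1-yl)-1-benzofuran-5-yl]chroman-4-olate, C4 configuration undefined (formed in the flask) | CC(C)=CCc1c([C@@H]2CC(O[Li])(N(C)OC)c3c(OCOC)cc(OCOC)cc3O2)cc2ccoc2c1OCOC | intermediate
23 | (2S)-5,7-bis(methoxymethoxy)-2-[7-(methoxymethoxy)-6-(3-methylbut-2-en-1-yl)-1-benzofuran-5-yl]-2,3-dihydro-4H-chromen-4-one | CC(C)=CCc1c([C@@H]2CC(=O)c3c(OCOC)cc(OCOC)cc3O2)cc2ccoc2c1OCOC | intermediate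
24 | (2S)-5,7-dihydroxy-2-[7-hydroxy-6-(3-methylbut-2-en-1-yl)-1-benzofuran-5-yl]-2,3-dihydro-4H-chromen-4-one | CC(C)=CCc1c([C@@H]2CC(=O)c3c(O)cc(O)cc3O2)cc2ccoc2c1O | target

**Step count**
Total: 13 steps. Longest linear sequence: 11 steps (steps 1–8, then 11, 12 and 13); steps 9 and 10 make the ring A fragment in parallel.

**Steps most likely to fail**

Step 11 (Mitsunobu etherification). The activated β-hydroxy amide may dehydrate to the cinnamamide, or the electron-rich benzylic alkoxyphosphonium may ionise and lose configuration. The fallback takes the carbonyl out of play during the substitution. It sets out from 16: LiBH4 in THF/MeOH should reduce the Weinreb amide to (1R)-1-[7-(methoxymethoxy)-6-(3-methylbut-2-en-1-yl)-1-benzofuran-5-yl]propane-1,3-diol F1. TBSCl and imidazole in CH2Cl2 silylate the primary hydroxyl to give (1R)-3-[(tert-butyldimethylsilyl)oxy]-1-[7-(methoxymethoxy)-6-(3-methylbut-2-en-1-yl)-1-benzofuran-5-yl]propan-1-ol F2. Mitsunobu coupling with 19 (PPh3, DIAD, toluene), now without acidic α-hydrogens, should give with inversion the (S)-configured ether [(3S)-3-[2-bromo-3,5-bis(methoxymethoxy)phenoxy]-3-[7-(methoxymethoxy)-6-(3-methylbut-2-en-1-yl)-1-benzofuran-5-yl]propoxy](tert-butyl)dimethylsilane F3. Bu4NF in THF frees (3S)-3-[2-bromo-3,5-bis(methoxymethoxy)phenoxy]-3-[7-(methoxymethoxy)-6-(3-methylbut-2-en-1-yl)-1-benzofuran-5-yl]propan-1-ol F4. TEMPO (cat.) with PhI(OAc)2 in aqueous MeCN oxidises it to (3S)-3-[2-bromo-3,5-bis(methoxymethoxy)phenoxy]-3-[7-(methoxymethoxy)-6-(3-methylbut-2-en-1-yl)-1-benzofuran-5-yl]propanoic acid F5. Coupling with N,O-dimethylhydroxylamine hydrochloride (EDC, HOBt, i-Pr2NEt) comes back to the route at 20.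

Step 12 (Parham cyclisation). Proton transfer from C3 to the aryllithium followed by β-elimination of the phenoxide, or attack of t-BuLi on the amide, may outrun ring closure. The fallback closes the same C4–C4a bond at the aldehyde oxidation level without a strong base. It sets out from 20: i-Bu2AlH in THF at −78 °C should give (3S)-3-[2-bromo-3,5-bis(methoxymethoxy)phenoxy]-3-[7-(methoxymethoxy)-6-(3-methylbut-2-en-1-yl)-1-benzofuran-5-yl]propanal F6. A Nozaki–Hiyama–Kishi reaction (CrCl2 in excess, NiCl2 cat., DMF, rt → 50 °C) adds the aryl–chromium species to the aldehyde and should give (2S)-5,7-bis(methoxymethoxy)-2-[7-(methoxymethoxy)-6-(3-methylbut-2-en-1-yl)-1-benzofuran-5-yl]chroman-4-ol F7 as a mixture of C4 epimers. Dess–Martin oxidation in CH2Cl2 comes back to the route at 23.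

Step 10 (ortho-bromination). Bromination may occur at C4 between the two MOM ethers, or twice. The fallback fixes the position by directed ortho-metalation. It sets out from 18: ClC(O)NEt2 with K2CO3 in MeCN gives 3,5-bis(methoxymethoxy)phenyl diethylcarbamate F8. s-BuLi/TMEDA in THF at −78 °C should lithiate between the carbamate and a MOM ether, and quenching with BrCCl2CCl2Br gives 2-bromo-3,5-bis(methoxymethoxy)phenyl diethylcarbamate F9. KOH in EtOH at reflux cleaves the carbamate and comes back to the route at 19.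

**Further compounds**
F1 | step 11 | (1R)-1-[7-(methoxymethoxy)-6-(3-methylbut-2-en-1-yl)-1-benzofuran-5-yl]propane-1,3-diol | CC(C)=CCc1c([C@@H](CCO)O)cc2ccoc2c1OCOC
F2 | step 11 | (1R)-3-[(tert-butyldimethylsilyl)oxy]-1-[7-(methoxymethoxy)-6-(3-methylbut-2-en-1-yl)-1-benzofuran-5-yl]propan-1-ol | CC(C)=CCc1c([C@@H](CCO[Si](C)(C)C(C)(C)C)O)cc2ccoc2c1OCOC
F3 | step 11 | [(3S)-3-[2-bromo-3,5-bis(methoxymethoxy)phenoxy]-3-[7-(methoxymethoxy)-6-(3-methylbut-2-en-1-yl)-1-benzofuran-5-yl]propoxy](tert-butyl)dimethylsilane | CC(C)=CCc1c([C@H](CCO[Si](C)(C)C(C)(C)C)Oc2cc(OCOC)cc(OCOC)c2Br)cc2ccoc2c1OCOC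
F4 | step 11 | (3S)-3-[2-bromo-3,5-bis(methoxymethoxy)phenoxy]-3-[7-(methoxymethoxy)-6-(3-methylbut-2-en-1-yl)-1-benzofuran-5-yl]propan-1-ol | CC(C)=CCc1c([C@H](CCO)Oc2cc(OCOC)cc(OCOC)c2Br)cc2ccoc2c1OCOC
F5 | step 11 | (3S)-3-[2-bromo-3,5-bis(methoxymethoxy)phenoxy]-3-[7-(methoxymethoxy)-6-(3-methylbut-2-en-1-yl)-1-benzofuran-5-yl]propanoic acid | CC(C)=CCc1c([C@H](CC(=O)O)Oc2cc(OCOC)cc(OCOC)c2Br)cc2ccoc2c1OCOC
F6 | step 12 | (3S)-3-[2-bromo-3,5-bis(methoxymethoxy)phenoxy]-3-[7-(methoxymethoxy)-6-(3-methylbut-2-en-1-yl)-1-benzofuran-5-yl]propanal | CC(C)=CCc1c([C@H](CC=O)Oc2cc(OCOC)cc(OCOC)c2Br)cc2ccoc2c1OCOC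
F7 | step 12 | (2S)-5,7-bis(methoxymethoxy)-2-[7-(methoxymethoxy)-6-(3-methylbut-2-en-1-yl)-1-benzofuran-5-yl]chroman-4-ol (C4 epimers) | CC(C)=CCc1c([C@@H]2CC(O)c3c(OCOC)cc(OCOC)cc3O2)cc2ccoc2c1OCOC
F8 | step 10 | 3,5-bis(methoxymethoxy)phenyl diethylcarbamate | CCN(CC)C(=O)Oc1cc(OCOC)cc(OCOC)c1
F9 | step 10 | 2-bromo-3,5-bis(methoxymethoxy)phenyl diethylcarbamate | CCN(CC)C(=O)Oc1cc(OCOC)cc(OCOC)c1Br
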